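**Retrosynthetic overview**
- The strategy rests on the two side chains at ring carbons C3 and C5 of the hexasubstituted aryl ring. Each ends in an isopropylidene C2'=C3' bond with no E/Z geometry, so both are cut at that bond by cross-metathesis, back to plain allyl groups and 2-methyl-2-butene.
- The two aryl–CH2 bonds (C3–C1' and C5–C1') go back to a double aromatic Claisen rearrangement of the 2,6-bis(allyl ether). C1 carries the benzoyl group, so each ether has a single free ortho CH.
- The oxygen pattern is set in two stages: the 4-OMe first, by selective methylation of 2,4,6-trihydroxybenzophenone, and the 6-OMe after the Claisen step, by monomethylation of the symmetrical diol, which leaves the chelated 2-OH.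
- No ring is formed anywhere in the route. Both benzene rings and the diaryl ketone are bought with the starting benzophenone.

Key step: step 5

Remark on the chemistry: the target has no stereocentre and no stereogenic double bond, so it is achiral and the "single enantiomer" requirement sets no stereochemical task. 2,4,6-Trihydroxybenzophenone, allyl bromide, 2-methyl-2-butene and dimethyl sulfate are taken as commercial.

**Step 1**
Reactants: 1 2,4,6-trihydroxybenzophenone
Product: 2 2,6-dihydroxy-4-methoxybenzophenone
Conditions: Me2SO4 (1.0 equiv), K2CO3 (1.1 equiv), acetone, 0 °C to rt
Reagents that add atoms: dimethyl sulfate, COS(=O)(=O)OC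
Why: Williamson O-methylation under weak base should pick out the 4-OH, which is para to the carbonyl, the most acidic hydroxyl and outside the hydrogen-bonded chelate that holds the two ortho hydroxyls at the benzoyl oxygen, so one equivalent of reagent should stop at the mono-ether.

**Step 2**
Reactants: 2 2,6-dihydroxy-4-methoxybenzophenone; 3 allyl bromide
Product: 4 2,6-bis(allyloxy)-4-methoxybenzophenone
Conditions: allyl bromide (3 equiv), K2CO3 (4 equiv), DMF, 60 °C
Reagents that add atoms: allyl bromide (3), C=CCBr
Why: Williamson O-allylation in a dipolar aprotic solvent with excess halide should carry both the free and the chelated hydroxyl to the ether and favours O- over C-alkylation of the ambident phenoxide.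

**Step 3**
Reactants: 4 2,6-bis(allyloxy)-4-methoxybenzophenone
Product: 6 3,5-diallyl-2,6-dihydroxy-4-methoxybenzophenone, via mono-rearranged phenol 5 (not isolated)
Conditions: PhNEt2, 200 °C, sealed tube, Ar
Reagents that add atoms: none
Why: Two consecutive aromatic Claisen rearrangements ([3,3]-sigmatropic shift, then tautomerisation back to the phenol) should place the allyl groups at C3 and C5, because each aryl allyl ether has only one open ortho carbon (C1 is blocked by the benzoyl group), and a plain allyl group arrives with its terminal CH=CH2 intact.

**Step 4**
Reactants: 6 3,5-diallyl-2,6-dihydroxy-4-methoxybenzophenone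
Product: 7 3,5-diallyl-2-hydroxy-4,6-dimethoxybenzophenone
Conditions: Me2SO4 (1.1 equiv), K2CO3 (1.5 equiv), acetone, reflux
Reagents that add atoms: dimethyl sulfate, COS(=O)(=O)OC
Why: Williamson O-methylation should stop after one methyl group, since the two hydroxyls are equivalent by symmetry (either gives the same mono-ether) and the one left over is locked in a six-membered hydrogen bond to the benzoyl oxygen and flanked on both sides, which makes it unreactive towards the weak base.

**Step 5**
Reactants: 7 3,5-diallyl-2-hydroxy-4,6-dimethoxybenzophenone; 8 2-methyl-2-butene
Product: 11 2-hydroxy-4,6-dimethoxy-3,5-bis(3-methylbut-2-enyl)benzophenone, via 5-allyl-3-prenyl mono-exchange intermediate 9 (not isolated), via 3-allyl-5-prenyl mono-exchange intermediate 10 (not isolated)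
Conditions: Grubbs II (5 mol%), 1,4-benzoquinone (10 mol%), 2-methyl-2-butene (large excess)/CH2Cl2, 40 °C, sealed tube
Reagents that add atoms: 2-methyl-2-butene (8), CC=C(C)C
Why: The second-generation ruthenium carbene adds [2+2] to each monosubstituted allyl alkene, and the ruthenacyclobutane formed with the isopropylidene unit of 2-methyl-2-butene cycloreverts to the ArCH2CH=C(CH3)2 alkene, the other fragment leaving as propene. The closest known reaction type is cross-metathesis of allylarenes and ortho-allylphenols with 2-methyl-2-butene, a reactive terminal alkene paired with a trisubstituted partner used in excess. No ring is closed and no stereocentre is made, and the new C2'=C3' bonds carry two identical methyl groups, so no E/Z selectivity is needed. The step needs cross-metathesis to win over homodimerisation of the allyl groups; the large excess of 2-methyl-2-butene secures this, and the trisubstituted product alkenes do not re-enter the cycle, so the mono-exchanged intermediates should funnel to the doubly exchanged compound. It also needs the allyl double bonds not to migrate into conjugation with the arene, which the mild temperature and the benzoquinone hydride scavenger address. In the substrate, the meta relation of the two allyl groups rules out ring-closing metathesis, and the phenol, held in a hydrogen bond to the benzoyl oxygen, should not interfere with the ruthenium centre.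

**Compound list**
1 | 2,4,6-trihydroxybenzophenone | O=C(c1ccccc1)c1c(O)cc(O)cc1O | starting material
2 | 2,6-dihydroxy-4-methoxybenzophenone | COc1cc(O)c(C(=O)c2ccccc2)c(O)c1 | intermediate
3 | allyl bromide | C=CCBr | starting material
4 | 2,6-bis(allyloxy)-4-methoxybenzophenone | COc1cc(OCC=C)c(C(=O)c2ccccc2)c(OCC=C)c1 | intermediate
5 | 3-allyl-6-allyloxy-2-hydroxy-4-methoxybenzophenone (mono-rearranged phenol, not isolated) | COc1cc(OCC=C)c(C(=O)c2ccccc2)c(O)c1CC=C | intermediate
6 | 3,5-diallyl-2,6-dihydroxy-4-methoxybenzophenone | COc1c(CC=C)c(O)c(C(=O)c2ccccc2)c(O)c1CC=C | intermediate
7 | 3,5-diallyl-2-hydroxy-4,6-dimethoxybenzophenone | COc1c(CC=C)c(O)c(C(=O)c2ccccc2)c(OC)c1CC=C | intermediate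
8 | 2-methyl-2-butene | CC=C(C)C | starting material
9 | 5-allyl-2-hydroxy-4,6-dimethoxy-3-(3-methylbut-2-enyl)benzophenone (not isolated) | COc1c(CC=C(C)C)c(O)c(C(=O)c2ccccc2)c(OC)c1CC=C | intermediate
10 | 3-allyl-2-hydroxy-4,6-dimethoxy-5-(3-methylbut-2-enyl)benzophenone (not isolated) | COc1c(CC=C)c(O)c(C(=O)c2ccccc2)c(OC)c1CC=C(C)C | intermediate
11 | 2-hydroxy-4,6-dimethoxy-3,5-bis(3-methylbut-2-enyl)benzophenone | COc1c(CC=C(C)C)c(O)c(C(=O)c2ccccc2)c(OC)c1CC=C(C)C | target

**Total step count:** 5
**Longest linear sequence:** 5 steps (1 → 2 → 4 → 6 → 7 → 11)

**Steps most likely to fail**

1. Step 5 (double cross-metathesis). The exchange may stall at the mono-prenyl stage, or a ruthenium hydride formed from decomposing catalyst may move the allyl double bonds into conjugation with the arene before they are exchanged. Fallback: give up alkylidene exchange and put the prenyl groups on directly by C-alkylation of the phloroglucinol nucleus. The fallback sets out from 1. Treatment with prenyl bromide (CC(C)=CCBr, about 2.2 equiv) in aqueous KOH at 0 °C should alkylate the two free ring carbons of the phenoxide and give 2,4,6-trihydroxy-3,5-bis(3-methylbut-2-enyl)benzophenone F1. Methylation of this with Me2SO4 (2 equiv) and K2CO3 in acetone should then etherify the 4-OH and one of the two equivalent ortho hydroxyls while the chelated hydroxyl stays free. The fallback comes back to the route at 11.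

2. Step 1 (selective 4-O-methylation). The methylation may run on to a second hydroxyl before the first equivalent is consumed, or stop short, so that the mono-ether is obtained in a mixture. Fallback: overshoot on purpose and then remove the two methyl groups next to the carbonyl. The fallback sets out from 1. Exhaustive methylation (excess Me2SO4, K2CO3, DMF, 60 °C) should give 2,4,6-trimethoxybenzophenone F2. Excess AlCl3 in CH2Cl2 or warm chlorobenzene, with an aqueous HCl work-up, should then cleave only the two methoxy groups ortho to the carbonyl, through aluminium chelates with the ketone oxygen, and leave the 4-OMe. The fallback comes back to the route at 2.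

3. Step 3 (double Claisen rearrangement). The second [3,3] shift may lag behind the first, and at 200 °C the ortho-allylphenol products may add their O–H across the neighbouring alkene or lose an allyl group. Fallback: replace the sigmatropic route by direct C-allylation. The fallback sets out from 2. Allyl bromide (3) in aqueous KOH, a protic medium that favours carbon over oxygen alkylation of the phenoxide, should allylate C3 and C5. The fallback comes back to the route at 6 and passes through no compound outside the list (F0).

**Further compounds**
F1 | step 5 | 2,4,6-trihydroxy-3,5-bis(3-methylbut-2-enyl)benzophenone | O=C(c1ccccc1)c1c(O)c(CC=C(C)C)c(O)c(CC=C(C)C)c1O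
F2 | step 1 | 2,4,6-trimethoxybenzophenone | COc1cc(OC)c(C(=O)c2ccccc2)c(OC)c1
F0 | step 3 | none | none
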